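- Amounts first: one target holds two substrate units, so I count in fractions of the charge, and a flask that merely makes target has the fraction t/(t+τ) in target at time t.

| flask | substrate | temperature | remark | time |
|---|---|---|---|---|
| epsilon | 5 mM | 94 °C | run made earlier |  |
| gamma | 7.5 mM | 102 °C | run made earlier |  |
| north-east | 10 mM | 90 °C |  | 50 min |
| east | 10 mM |  | at 90 °C until 40 min, from then on at 105 °C | 50 min |
| south-west | 10 mM | 105 °C |  | 50 min |

| run | time / min | target / % |
|---|---|---|
| epsilon | 3.00 | 4.7 |
| epsilon | 5.00 | 6.3 |
| epsilon | 8.00 | 7.8 |
| epsilon | 15.0 | 15.6 |
| epsilon | 25.0 | 21.1 |
| epsilon | 40.0 | 26.5 |
| gamma | 3.00 | 8.1 |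
| gamma | 6.00 | 13.5 |
| gamma | 12.0 | 18.5 |
| gamma | 15.0 | 22.2 |
| gamma | 20.0 | 23.7 |

(scatter of a reading: 1 percentage point)

- percent here means substrate units held: one target counts as two
- a reading or a percentage of target counts all its forms, free or not

1. the best flask by amount of target, in percent of the substrate charged; "all alike" if 1.5 percentage points covers them all (north-east / east / south-west / all alike)
2. amount of target at the end, in percent of the substrate charged, north-east
3. amount of target at the end, in percent of the substrate charged, east
4. amount of target at the end, in percent of the substrate charged, south-west

- Early readings, where I assume little has been lost, give τ = t(1−x)/x: 74.4 min in epsilon and 38.4 min in gamma, each carrying the scatter of one reading.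
- I take τ as inverse to the charge and join the two runs on a logarithmic line in temperature, which gives north-east a making time of 42.2 min: the time in which a flask without loss turns half of its charge into target, the first half-life of a second-order step.
- One extreme is that lossless flask, which gives north-east 54.2% at 50 min.
- The other extreme freezes target at the last epsilon reading, 26.5%, reached at t/τ = 0.538, while north-east runs to 1.18.
- I place north-east between them, as an estimate of mine and not as a bound. Epsilon's last gain, read from two scattered readings, was 0.550 of the lossless gain, and if north-east keeps that share from there on, I expect 37.1%.
- Gamma's last reading stands lower than epsilon's at nearly equal t/τ, 0.520, by 2.8 percentage points against a scatter of 1 point per reading. Gamma differs from epsilon in charge as well as in temperature, so I take this as a hint, not a proof, that heat costs target, and on that hint I rank north-east first, east second, with its last 10.0 min hot, and south-west third.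
- The forecast gives north-east as best, with 45% there, 27% in east and 24% in south-west, on the ground “That points to a reversible, exothermic reaction”.
- The flasks give north-east as best, with 34.0% there, 30.8% in east and 22.8% in south-west; at 50.0 min, north-east holds 20.1% side product.

    substrate + target → side product (k = 2.60 /M/min, Ea = 86.0 kJ/mol)
    substrate + target ⇌ idle adduct, settled at all times (K = 62.0 /M, ΔH = −59.0 kJ/mol)
    2 substrate → target (k = 1.10 /M/min, Ea = 52.0 kJ/mol)
    (constants at 90 °C)

- Against its lossless 54.2%, north-east stands 20 points lower. For north-east left until 12 min, the same making time gives a lossless 22.1%, and that flask holds 18.3% target.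

(The earlier runs and the new flask were computed with constants of no real substance; noise was put on by code.)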